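In a one-step world each starting complex becomes complex with two exchanged by setting free one leaving ligand, so with the gas held, the odds [two exchanged]/[starting complex] fall as [leaving ligand] rises. One number then carries a flask: the crossover level, odds times [leaving ligand], at which both complexes stand equal. In logarithms, log odds = log crossover − log [leaving ligand].

common to all: starting complex 10 mM

| charge | leaving ligand | gas | temperature | remark | time |
|---|---|---|---|---|---|
| blue | 20 mM | 2 mM (held) | 40 °C | the very flask that is asked about, followed so far |  |
| grey | 30 mM | 2 mM (held) | 25 °C | run made earlier |  |
| flask | 20.0 mM | 2.0 mM (held) | 40 °C |  | 2.0 h |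

| run | time / min | complex with two exchanged / % |
|---|---|---|
| blue | 10.0 | 12.8 |
| blue | 30.0 | 22.0 |
| blue | 60.0 | 24.3 |
| blue | 80.0 | 23.8 |
| blue | 120 | 24.5 |
| grey | 0.667 | 0 |
| grey | 1.33 | 1.4 |
| grey | 3.00 | 1.2 |
| grey | 4.00 | 2.0 |
| grey | 8.00 | 5.9 |

(readings scatter by 1 percentage point)

- north-west: at 2.0 h take out 90 % of the leaving ligand then present, then wait 40 min
- west: at 2.0 h add starting complex, 50.0 % of the amount charged, then wait 40 min
- east: change nothing and wait 40 min more
- north-east: at 2.0 h raise the temperature by 25 K, then wait 40 min

- additions leave the volume as it is
- at the start none of the gas is in solution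

- complex with two exchanged, in percent of the starting complex first charged, at 2.0 h
- which option adds most complex with two exchanged ("none" when 2 percentage points or less is all one gets) (north-west / west / east / north-east / none)
- complex with two exchanged present, in percent of the starting complex first charged, after north-west
- complex with two exchanged present, in percent of the starting complex first charged, after east

The blue readings stay flat from 60.0 min to 120 min, within the scatter of 1 percentage point, at a mean of 24.2 %. My reckoning therefore keeps that level for "now" and for east. The first reading, at 10.0 min, is already about half of it. In the one-step reckoning, one leaving ligand comes free per complex and the rest counts as starting complex. So [leaving ligand] stands at 22.4 mM, and the blue flask gives a crossover level of 7.16 mM.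

For north-west, my bracket holds within the one-step reckoning, and the plateau is its first floor. Removal lowers log [leaving ligand] by one, lifting log odds from −0.496 to 0.504, a first ceiling of 76.1 %. Reaching that ceiling would bring [leaving ligand] up to 7.44 mM, which raises the floor to 49.0 %. That floor means [leaving ligand] of at least 4.73 mM, which lowers the ceiling to 60.2 %. Even the floor's gain of 25 points exceeds the margin of 2 points, so north-west is my choice among the options reckoned.

The forecast says 24.3 % now, 24.3 % after east, north-west as best and 59 % after north-west, on the ground “Re-equilibration releases ligand”. Its north-west value stands inside my bracket, under the ceiling and over the floor.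

The flask gives 24.9 % now, 24.9 % after east, and north-west as best, with a gain of 16 points. After north-west it holds 40.8 %, below the bracket.

    gas ⇌ incoming ligand, rate k1*(csat - [incoming ligand]) (kL = 0.0100 s⁻¹)
    complex with two exchanged + incoming ligand ⇌ leaving ligand + complex with three exchanged (K = 3.80, k = 9.70 M⁻¹ s⁻¹, Ea = 55.0 kJ mol⁻¹, ΔH = −61.0 kJ mol⁻¹)
    complex with one exchanged + incoming ligand ⇌ leaving ligand + complex with two exchanged (K = 8.60, k = 5.80 M⁻¹ s⁻¹, Ea = 42.0 kJ mol⁻¹, ΔH = −21.0 kJ mol⁻¹)
    starting complex + incoming ligand ⇌ leaving ligand + complex with one exchanged (K = 30.0, k = 3.60 M⁻¹ s⁻¹, Ea = 39.0 kJ mol⁻¹, ΔH = 20.0 kJ mol⁻¹)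
    (constants at 40 °C)

In the flask at 120 min, the step from two to three exchanged, taken alone, relaxes both ways together with a half-life of 0.0924 min, short against 2.0 h. At 1200 min the flask still holds 24.9 %, which is thermodynamic control. With the flask's own [leaving ligand], 157 % of its charge, and what is not complex with two exchanged counted on the other side of the odds, the crossover level comes to 10.4 mM, against 7.16 mM from the plateau.

In the neighbour flask charged with 8.0 mM of leaving ligand, 7.16 mM gives 37.8 %. The simulation gives 32.4 %.

(The runs are calculated with constants of no real substance, noise included.)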